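## Structural features

The target is a symmetrical bis-quinone. Two identical 2-hydroxy-5-methoxy-6-methyl-1,4-benzoquinone rings (ring A and ring B, each numbered C1 to C6 with C1 and C4 as the carbonyl carbons) are joined through their C3 atoms by an unbranched chain of thirteen methylene carbons (C1' to C13'). There is no stereocentre and no ring fusion, so the problem is one of regiochemistry and of the timing of functional groups. Each ring is fully substituted in the order C1=O, C2–OH, C3–chain, C4=O, C5–OMe, C6–Me, so the free hydroxyl must sit next to the chain carbon and the methyl ether next to the ring methyl. The hydroxyquinone is a vinylogous acid and the methoxyquinone a vinylogous ester; both are sensitive to hydroxide, amines, reductants and hot acid, which argues for unveiling the quinones only after all carbon–carbon bonds exist. The chain has an odd number of carbons, so it is most naturally assembled from a central C11 unit and one carbon from each ring precursor. The real difficulty is to put the chain on C3 between two oxygenated carbons and then to tell the C2 oxygen from the C5 oxygen, whose surroundings differ only by chain versus methyl. The key step uses the fact that C3 is ortho to the C4 oxygen: with that oxygen as a free phenol and its other ortho position blocked by the C5 methoxy, a formyl carbon (the future C1') can be placed on C3 alone, and two such aldehydes are then joined to C2'–C12' by a double olefination that forms C1'=C2' and C12'=C13'.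

## Logic of the disconnections

**15 back to 14.** No skeletal bond is cut. Each C2 hydroxyl is traced back to an oxirane across C2–C3 (the O–C3 bond is added in the retrosynthetic sense). A ring carbon bearing hydrogen next to a quinone carbonyl is the one place where oxygen can still be introduced after the ring is complete, and the oxirane can isomerise in only one direction because C3 has no hydrogen. The gain is that the C2 oxygen need not be carried, and kept distinct from the C5 methoxy, through the whole route. The forward step needs an acid strong enough to open the oxirane that still spares the C5 vinylogous methyl ester.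

**14 back to 13.** The O–C2 and O–C3 bonds of each oxirane are cut. This leaves a quinone with a single free ring position, a much simpler and more stable compound. The forward step needs a nucleophilic oxidant that attacks the C2=C3 bond (hydrogen and alkyl) in both rings and leaves the C5=C6 bond (methoxy and methyl) and the methoxy group itself alone.

**13 back to 12.** The C1 and C4 carbonyls are returned to aryl methyl ethers. The reason is that an electron-rich arene tolerates ylides, strong base and hydrogenation, which a quinone does not. Both head groups become ordinary trimethoxytoluene units. The forward oxidative demethylation must take the para-related C1/C4 pair and leave the C5 ether.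

**12 back to 11.** No bond is cut; unsaturation is added at C1'–C2' and C12'–C13' to create the olefination retron. The forward step is the hydrogenation of two styrene-type alkenes, which must not touch the aryl ethers.

**11 back to 6 and 9 (through 10).** Both C1'=C2' and C12'=C13' are cut at once. These are the chain bonds nearest the rings, so the cut exposes C1' as an aldehyde carbon, which is what phenol-directed formylation can deliver at C3, and it divides the odd chain into 1 + 11 + 1 carbons. The whole skeleton falls into two molecules of one small aromatic aldehyde and one symmetrical C11 linchpin. The forward step must bring both ends of 10 to reaction.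

**9 back to 7 and 8.** The two C–P bonds are cut. Both fragments are catalogue chemicals. The forward double quaternisation must go to completion so that no mono-salt is carried into the olefination.

**6 back to 5.** The O–CH3 bond on the C4 oxygen is cut. That oxygen has to be a free phenol for the formylation but an ether during ylide chemistry, and a methyl ether is removed later in the same oxidation that makes the quinone. The forward step is a simple O-alkylation of a hydrogen-bonded phenol.

**5 back to 3 (through 4).** The C3–C1' bond is cut. The phenol has only one free ortho position, so a phenoxide-directed formylation can place the carbon nowhere else. This removes the only regiochemical question of the arene synthesis. The forward step must be strictly ortho-selective and must stop at the aldehyde oxidation level.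

**3 back to 1 (through 2).** The C4–O bond is exchanged for a C4–CHO bond (peracid oxidation retron). This reaches a commercial benzaldehyde that already has the C5 methoxy, C6 methyl and C1 methoxy in place. The forward step needs aryl migration to be favoured over hydride migration, which the ortho and para methoxy groups provide.

## Other disconnections considered

**Alternative 1:** The cut is made inside each ring, at the bond from C3 to one neighbouring ring carbon and at the bond from C6 to one oxygen-bearing neighbour.
- Forward key step: the bis-enone A1 and a malonic diester, under alkoxide, undergo Michael addition at both enone termini followed by Claisen closure through the ethyl ketone methylene. This gives the bis(cyclohexanedione ester) A2.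
- Continuation: hydrolysis, decarboxylation and dehydrogenation would give the bis-resorcinol A3. A para-selective phenol oxidation and O-methylation would then rejoin the chosen route at 13.
- In favour: both rings come from cheap acyclic material, the chain is present from the start and no phosphorus waste arises. The two ring CH positions of A3 are equivalent, so the first ring oxidation has no regiochemical issue; on that point the alternative is the equal of the chosen plan.
- Against: the annulation delivers only the C1 and C5 oxygens. C4 and C2 must still be oxidised afterwards, so the awkward late hydroxylation (steps 8 and 9) is not avoided. A2 forms as a mixture of stereoisomers and enols that is useful only after a harsh two-fold aromatisation, and A1 needs a long-chain difunctional precursor of its own.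
- Comparison: the mechanism (anionic Michael–Claisen cascade) is as dependable as a Wittig reaction. Structurally it builds what the chosen plan buys, and in step count it is longer: about seven steps from A1 to 13, against six steps (steps 1 to 3 and 5 to 7) in the longest line from 1 to 13.

**Alternative 2:** The cut is the central C7'–C8' bond, with one extra carbon carried and later excised.
- Forward key step: the acid chloride A4 is dehydrochlorinated by a tertiary amine to an alkylketene, which dimerises head to tail by [2+2] cycloaddition to the alkylidene-β-lactone A5.
- Continuation: hydrolysis and decarboxylation would give the ketone A6, and Wolff–Kishner reduction would give 12.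
- In favour: both halves come from a single arm, so the symmetry of the target is used fully. Each bond-forming event is a simple dimerisation, not a two-fold reaction on one bis-reagent, so there is no half-reacted material to remove; on that point it is better than the chosen plan. Ketene dimerisation of long-chain acid chlorides is robust.
- Against: A4 must itself be made from 6 by an olefination with an ω-carboxy ylide, hydrogenation and chlorination. The alternative therefore contains the chemistry of the chosen plan and adds to it. A carbonyl is introduced only to be removed, and one carbon is lost to reach the odd chain length.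
- Comparison: the arene and its regiochemical control are identical, and the endgame from 12 is the same. About six steps separate 6 from 12, against two in the chosen plan, so the step economy is clearly worse.

**Alternative 3:** The cut is the C4–C5 bond of each ring, so that each quinone is assembled from a four-carbon squarate-derived unit (C1 to C4, with the chain on C3) and a two-carbon alkenyl unit (C5 and C6).
- Forward key step: heating the tethered bis(alkenyl-hydroxycyclobutenone) A7 opens each four-membered ring to a dienylketene. A 6π electrocyclisation and tautomerisation then give the bis-hydroquinone A8.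
- Continuation: oxidation would give the bis(isopropoxy-methoxyquinone) A9, and selective cleavage of the secondary isopropyl ether would give 15.
- In favour: every ring substituent is placed by construction, and the C2 oxygen arrives as an isopropyl ether that is chemically distinct from the C5 methyl ether. No late C–H hydroxylation of a quinone is needed; on this point the alternative is better than the chosen plan. From a tethered bis-cyclobutenedione the sequence is also shorter on paper.
- Against: A7 needs a C13 α,ω-dimetallic reagent that adds exactly once to each of two squaric esters, and then a regioselective carbonyl addition of a β-methoxy alkenyl-lithium at both ends. Any regiochemical leakage in these four additions gives constitutional isomers that would be hard to separate from a symmetrical dimer. The reagents are less accessible than 1, 7 and 8, and A8 is air-sensitive.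
- Comparison: the pericyclic cascade is mechanistically clean and differentiates the oxygens better. Once reagent preparation is counted the step economy is roughly equal. The chosen plan relies on more ordinary reagents and keeps its one regiochemical decision (step 2) on a small, easily purified compound.

Key step: step 5

Remark: ring locants C1–C6 and chain locants C1'–C13' used in the discussion are those of the target; systematic names of intermediates carry their own locants.
Remark: since 1 has no free hydroxyl, the aldehyde-to-phenol conversion is run as a peracid Baeyer–Villiger oxidation with formate cleavage and not under alkaline peroxide.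
Assumption: 11 is drawn as the (1Z,12Z)-isomer expected to predominate; any (E)-alkene converges on 12 in step 6, and 14 is carried as a mixture of oxirane stereoisomers that converges on 15.

## Route

Step 1
Reactants: 1 2,4-dimethoxy-3-methylbenzaldehyde
Product: 3 2,4-dimethoxy-3-methylphenol, via aryl formate 2 (not isolated)
Conditions: mCPBA, CH2Cl2, 0 °C → rt; then K2CO3, MeOH, rt
Reagents that add atoms: 3-chloroperoxybenzoic acid, OOC(=O)c1cccc(Cl)c1
Why: Baeyer–Villiger oxidation of an electron-rich benzaldehyde (Dakin-type outcome): the ortho and para methoxy groups make the aryl group migrate in the Criegee adduct, giving formate 2, which is cleaved by methanolysis to the phenol.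

Step 2
Reactants: 3 2,4-dimethoxy-3-methylphenol
Product: 5 2-hydroxy-3,5-dimethoxy-4-methylbenzaldehyde, via salicyl alcohol 4 (not isolated)
Conditions: MgCl2, Et3N, (CH2O)n, MeCN, reflux; then 1 M HCl
Reagents that add atoms: paraformaldehyde (reacting as formaldehyde), C=O
Why: Casnati–Skattebøl ortho-formylation: the magnesium phenoxide delivers formaldehyde through a six-membered chelate to the only free ortho carbon (the other is blocked by methoxy), and the benzylic alkoxide 4 is oxidised to the aldehyde by hydride transfer to a second formaldehyde.

Step 3
Reactants: 5 2-hydroxy-3,5-dimethoxy-4-methylbenzaldehyde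
Product: 6 2,3,5-trimethoxy-4-methylbenzaldehyde
Conditions: MeI, K2CO3, DMF, rt
Reagents that add atoms: iodomethane, CI
Why: Williamson O-methylation; the hydrogen-bonded salicylaldehyde phenol is acidic enough for carbonate, and the non-enolisable aldehyde is untouched.

Step 4
Reactants: 7 1,11-dibromoundecane; 8 triphenylphosphine (2.2 equiv)
Product: 9 undecane-1,11-diylbis(triphenylphosphonium) dibromide
Conditions: MeCN, reflux, 48 h; precipitation with Et2O, drying under vacuum
Reagents that add atoms: none
Why: Double SN2 quaternisation of a primary α,ω-dibromide; the excess phosphine and long reaction time drive both ends to the salt, which is freed from neutral material by precipitation.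

Step 5
Reactants: 9 undecane-1,11-diylbis(triphenylphosphonium) dibromide; 6 2,3,5-trimethoxy-4-methylbenzaldehyde (2.3 equiv)
Product: 11 (1Z,12Z)-1,13-bis(2,3,5-trimethoxy-4-methylphenyl)trideca-1,12-diene, via bis-ylide 10 (not isolated)
Conditions: NaN(SiMe3)2 (2.1 equiv), THF, 0 °C; then 6, −78 °C → rt
Reagents that add atoms: none
Why: NaN(SiMe3)2 removes one proton next to each phosphorus of 9 to give the bis-ylide 10. Each ylide carbon then adds to the carbonyl of one molecule of 6 in an asynchronous [2+2] cycloaddition to an oxaphosphetane, which fragments by cycloreversion to the C1'=C2' (or C12'=C13') alkene and triphenylphosphine oxide; under these lithium-free conditions the cis-oxaphosphetane and hence the (Z)-alkene should predominate. The closest known reaction type is the Wittig olefination of aromatic aldehydes with non-stabilised α,ω-alkanediyl bis-ylides. No ring is closed and no stereocentre is created, and the alkene geometry is of no consequence because both double bonds are saturated in step 6. The selectivity that matters is completeness, meaning that both termini must olefinate. This is secured by forming 10 fully before the electrophile is added (no amide base is left to attack the aldehyde), by the non-enolisable nature of 6, by a small excess of 6, and by the nine-methylene spacer that lets the two ylide centres react independently. Because 6 is monofunctional, neither oligomerisation nor cyclisation is open to the mono-olefinated ylide, so the only by-product class to expect is half-reacted phosphonium salt, which is removed by its polarity. The position of the chain on each ring was already fixed in step 2, since the aldehyde carbon is C1'.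

Step 6
Reactants: 11 (1Z,12Z)-1,13-bis(2,3,5-trimethoxy-4-methylphenyl)trideca-1,12-diene
Product: 12 1,13-bis(2,3,5-trimethoxy-4-methylphenyl)tridecane
Conditions: H2 (1 atm), 10% Pd/C, EtOAc, rt
Reagents that add atoms: none
Why: Heterogeneous catalytic hydrogenation of two disubstituted styrene-type alkenes; aryl methyl ethers are inert, and both alkene geometries give the same product.

Step 7
Reactants: 12 1,13-bis(2,3,5-trimethoxy-4-methylphenyl)tridecane
Product: 13 1,13-bis(5-methoxy-4-methyl-3,6-dioxocyclohexa-1,4-dien-1-yl)tridecane
Conditions: (NH4)2Ce(NO3)6 (5 equiv), MeCN/H2O, 0 °C
Reagents that add atoms: water, O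
Why: Oxidative demethylation: one-electron oxidation by tetravalent cerium gives the arene radical cation, water adds at the two para-related methoxy-bearing carbons (C1 and C4) and methanol is expelled to give the para-quinone; the 1,4-dimethoxy pair is normally oxidised in preference to the adjacent pair in 1,2,4-trimethoxyarenes, so the C5 ether is kept.

Step 8
Reactants: 13 1,13-bis(5-methoxy-4-methyl-3,6-dioxocyclohexa-1,4-dien-1-yl)tridecane
Product: 14 1,13-bis(3-methoxy-4-methyl-2,5-dioxo-7-oxabicyclo[4.1.0]hept-3-en-1-yl)tridecane
Conditions: 30% aq H2O2, Na2CO3, THF/H2O, 0 °C
Reagents that add atoms: hydrogen peroxide, OO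
Why: Weitz–Scheffer nucleophilic epoxidation: hydroperoxide adds in conjugate fashion to the unsubstituted ring CH (C2) and the enolate closes on oxygen, whereas the C5=C6 bond is a tetrasubstituted vinylogous ester and far less electrophilic; the cis-fused oxirane stereocentres form without control and are erased in step 9.

Step 9
Reactants: 14 1,13-bis(3-methoxy-4-methyl-2,5-dioxo-7-oxabicyclo[4.1.0]hept-3-en-1-yl)tridecane
Product: 15 1,13-bis(2-hydroxy-5-methoxy-4-methyl-3,6-dioxocyclohexa-1,4-dien-1-yl)tridecane (target)
Conditions: conc. H2SO4 on SiO2, CH2Cl2, 0 °C → rt
Reagents that add atoms: none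
Why: Acid-promoted isomerisation of a 2,3-epoxy-1,4-dione that carries one oxirane hydrogen (the classical epoxyquinone to hydroxyquinone rearrangement): cleavage of the O–C3 bond and loss of the C2 proton restore the C2=C3 bond with the oxygen left on C2, and because C3 has no hydrogen the hydroxyl can appear only at C2.

## Compound list

1 | 2,4-dimethoxy-3-methylbenzaldehyde | COc1ccc(C=O)c(OC)c1C | starting material
2 | 2,4-dimethoxy-3-methylphenyl formate | COc1ccc(OC=O)c(OC)c1C | intermediate (not isolated)
3 | 2,4-dimethoxy-3-methylphenol | COc1ccc(O)c(OC)c1C | intermediate
4 | 6-(hydroxymethyl)-2,4-dimethoxy-3-methylphenol (present as its magnesium salt) | COc1cc(CO)c(O)c(OC)c1C | intermediate (not isolated)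
5 | 2-hydroxy-3,5-dimethoxy-4-methylbenzaldehyde | COc1cc(C=O)c(O)c(OC)c1C | intermediate
6 | 2,3,5-trimethoxy-4-methylbenzaldehyde | COc1cc(C=O)c(OC)c(OC)c1C | intermediate
7 | 1,11-dibromoundecane | BrCCCCCCCCCCCBr | starting material
8 | triphenylphosphine | c1ccc(cc1)P(c1ccccc1)c1ccccc1 | starting material
9 | undecane-1,11-diylbis(triphenylphosphonium) dibromide | [Br-].[Br-].c1ccc(cc1)[P+](c1ccccc1)(c1ccccc1)CCCCCCCCCCC[P+](c1ccccc1)(c1ccccc1)c1ccccc1 | intermediate
10 | undecane-1,11-diylidenebis(triphenylphosphorane) (bis-ylide) | c1ccc(cc1)P(c1ccccc1)(c1ccccc1)=CCCCCCCCCCC=P(c1ccccc1)(c1ccccc1)c1ccccc1 | intermediate (not isolated)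
11 | (1Z,12Z)-1,13-bis(2,3,5-trimethoxy-4-methylphenyl)trideca-1,12-diene | COc1cc(/C=C\CCCCCCCCC/C=C\c2cc(OC)c(C)c(OC)c2OC)c(OC)c(OC)c1C | intermediate
12 | 1,13-bis(2,3,5-trimethoxy-4-methylphenyl)tridecane | COc1cc(CCCCCCCCCCCCCc2cc(OC)c(C)c(OC)c2OC)c(OC)c(OC)c1C | intermediate
13 | 1,13-bis(5-methoxy-4-methyl-3,6-dioxocyclohexa-1,4-dien-1-yl)tridecane | COC1=C(C)C(=O)C=C(CCCCCCCCCCCCCC2=CC(=O)C(C)=C(OC)C2=O)C1=O | intermediate
14 | 1,13-bis(3-methoxy-4-methyl-2,5-dioxo-7-oxabicyclo[4.1.0]hept-3-en-1-yl)tridecane (oxiranes cis-fused; stereoisomer mixture) | COC1=C(C)C(=O)C2OC2(CCCCCCCCCCCCCC23OC2C(=O)C(C)=C(OC)C3=O)C1=O | intermediate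
15 | 1,13-bis(2-hydroxy-5-methoxy-4-methyl-3,6-dioxocyclohexa-1,4-dien-1-yl)tridecane | COC1=C(C)C(=O)C(O)=C(CCCCCCCCCCCCCC2=C(O)C(=O)C(C)=C(OC)C2=O)C1=O | target

## Step count and least certain steps

Total: 9 steps. Longest linear sequence: 8 steps (steps 1, 2, 3, 5, 6, 7, 8, 9 from 1); step 4 is a one-step convergent branch.

**Step 5 (key step).**
- Most likely failure: incomplete olefination at the second terminus. The bis-salt 9 is hygroscopic and sparingly soluble in THF, so slow or partial ylide formation, or partial protonation of one ylide centre by moisture, would leave half-reacted material.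
- Fallback (sets out from 7 and 6, rejoins at 12): 7 would be converted with Mg turnings in THF into undecane-1,11-diylbis(magnesium bromide) F1. This adds to two equivalents of 6 to give 1,13-bis(2,3,5-trimethoxy-4-methylphenyl)tridecane-1,13-diol F2 as a diastereomer mixture. Ionic deoxygenation of both electron-rich benzylic alcohols with Et3SiH and CF3CO2H in CH2Cl2 should then give 12 directly. The C1'–C2' and C12'–C13' bonds are thus formed by carbonyl addition instead of olefination, and steps 4 to 6 are replaced.

**Step 8.**
- Most likely failure: loss of chemoselectivity under basic peroxide. This means addition–elimination of hydroperoxide or hydroxide at the methoxy-bearing carbon (loss of the methyl ether), base-induced tautomerisation or oligomerisation of the alkylquinone, and incomplete reaction at the second ring.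
- Fallback (sets out from 13, rejoins at 15): Thiele–Winter acetoxylation of 13 (Ac2O, catalytic H2SO4) adds acetate at the single free ring position while the quinone is reduced and acetylated, giving 1,13-bis(2,3,6-triacetoxy-5-methoxy-4-methylphenyl)tridecane F3. Acid methanolysis (HCl, MeOH, under argon) gives 1,13-bis(2,3,6-trihydroxy-5-methoxy-4-methylphenyl)tridecane F4, and oxidation with FeCl3 or air should give 15. No oxirane and no basic oxidant are involved, and step 9 is bypassed as well.

**Step 9.**
- Most likely failure: acid cleavage of the vinylogous methyl ester at C5 in competition with oxirane opening, or incomplete rearrangement of one of the two rings on the solid support.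
- Fallback (sets out from 12, rejoins at 15): the one free position of each ring of 12 is brominated (NBS, MeCN, 0 °C) to 1,13-bis(2-bromo-3,5,6-trimethoxy-4-methylphenyl)tridecane F5. Oxidation with (NH4)2Ce(NO3)6 as in step 7 gives 1,13-bis(2-bromo-5-methoxy-4-methyl-3,6-dioxocyclohexa-1,4-dien-1-yl)tridecane F6. Addition–elimination of hydroxide at the bromine-bearing carbon (dilute aqueous KOH, THF, 0 °C, then acidification) should give 15. The C2 oxygen is introduced by substitution of a far better leaving group than methoxide, without any strong acid.

**Step 7.**
- Most likely failure: erosion of regiocontrol in the oxidative demethylation (ortho-quinone formation from the adjacent methoxy pair) and oxidative coupling of the electron-rich rings.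
- Fallback (sets out from 5, rejoins at 13): 5 is benzylated (BnBr, K2CO3, DMF) to 2-(benzyloxy)-3,5-dimethoxy-4-methylbenzaldehyde F7. The double Wittig reaction with 10 gives (1Z,12Z)-1,13-bis[2-(benzyloxy)-3,5-dimethoxy-4-methylphenyl]trideca-1,12-diene F8. Hydrogenation over Pd/C saturates both alkenes and removes both benzyl groups to give 6,6'-(tridecane-1,13-diyl)bis(2,4-dimethoxy-3-methylphenol) F9. PhI(OAc)2 in aqueous MeCN then oxidises each para-methoxyphenol to the para-quinone 13; the position of the free phenol dictates which methoxy group is lost.

## Further compounds

F1 | step 5 | undecane-1,11-diylbis(magnesium bromide) | Br[Mg]CCCCCCCCCCC[Mg]Br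
F2 | step 5 | 1,13-bis(2,3,5-trimethoxy-4-methylphenyl)tridecane-1,13-diol (diastereomer mixture) | COc1cc(C(O)CCCCCCCCCCCC(O)c2cc(OC)c(C)c(OC)c2OC)c(OC)c(OC)c1C
F3 | step 8 | 1,13-bis(2,3,6-triacetoxy-5-methoxy-4-methylphenyl)tridecane | COc1c(C)c(OC(C)=O)c(OC(C)=O)c(CCCCCCCCCCCCCc2c(OC(C)=O)c(OC(C)=O)c(C)c(OC)c2OC(C)=O)c1OC(C)=O
F4 | step 8 | 1,13-bis(2,3,6-trihydroxy-5-methoxy-4-methylphenyl)tridecane | COc1c(C)c(O)c(O)c(CCCCCCCCCCCCCc2c(O)c(O)c(C)c(OC)c2O)c1O
F5 | step 9 | 1,13-bis(2-bromo-3,5,6-trimethoxy-4-methylphenyl)tridecane | COc1c(Br)c(CCCCCCCCCCCCCc2c(Br)c(OC)c(C)c(OC)c2OC)c(OC)c(OC)c1C
F6 | step 9 | 1,13-bis(2-bromo-5-methoxy-4-methyl-3,6-dioxocyclohexa-1,4-dien-1-yl)tridecane | COC1=C(C)C(=O)C(Br)=C(CCCCCCCCCCCCCC2=C(Br)C(=O)C(C)=C(OC)C2=O)C1=O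
F7 | step 7 | 2-(benzyloxy)-3,5-dimethoxy-4-methylbenzaldehyde | COc1cc(C=O)c(OCc2ccccc2)c(OC)c1C
F8 | step 7 | (1Z,12Z)-1,13-bis[2-(benzyloxy)-3,5-dimethoxy-4-methylphenyl]trideca-1,12-diene | COc1cc(/C=C\CCCCCCCCC/C=C\c2cc(OC)c(C)c(OC)c2OCc2ccccc2)c(OCc2ccccc2)c(OC)c1C
F9 | step 7 | 6,6'-(tridecane-1,13-diyl)bis(2,4-dimethoxy-3-methylphenol) | COc1cc(CCCCCCCCCCCCCc2cc(OC)c(C)c(OC)c2O)c(O)c(OC)c1C
A1 | alternative 1 | (4E,19E)-tricosa-4,19-diene-3,21-dione | CCC(=O)/C=C/CCCCCCCCCCCCC/C=C/C(=O)CC
A2 | alternative 1 | dimethyl 6,6'-(tridecane-1,13-diyl)bis(3-methyl-2,4-dioxocyclohexane-1-carboxylate) (stereoisomer and enol mixture) | CC1C(=O)CC(CCCCCCCCCCCCCC2CC(=O)C(C)C(=O)C2C(=O)OC)C(C(=O)OC)C1=O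
A3 | alternative 1 | 5,5'-(tridecane-1,13-diyl)bis(2-methylbenzene-1,3-diol) | Cc1c(O)cc(CCCCCCCCCCCCCc2cc(O)c(C)c(O)c2)cc1O
A4 | alternative 2 | 7-(2,3,5-trimethoxy-4-methylphenyl)heptanoyl chloride | COc1cc(CCCCCCC(Cl)=O)c(OC)c(OC)c1C
A5 | alternative 2 | (Z)-4-[6-(2,3,5-trimethoxy-4-methylphenyl)hexylidene]-3-[5-(2,3,5-trimethoxy-4-methylphenyl)pentyl]oxetan-2-one (racemic at C3) | O=C1O/C(=C\CCCCCc2cc(OC)c(C)c(OC)c2OC)C1CCCCCc1cc(OC)c(C)c(OC)c1OC
A6 | alternative 2 | 1,13-bis(2,3,5-trimethoxy-4-methylphenyl)tridecan-7-one | COc1cc(CCCCCCC(=O)CCCCCCc2cc(OC)c(C)c(OC)c2OC)c(OC)c(OC)c1C
A7 | alternative 3 | 2,2'-(tridecane-1,13-diyl)bis{4-hydroxy-3-isopropoxy-4-[(E)-1-methoxyprop-1-en-2-yl]cyclobut-2-en-1-one} (stereoisomer mixture at the carbinol carbons) | CO/C=C(\C)C1(O)C(OC(C)C)=C(CCCCCCCCCCCCCC2=C(OC(C)C)C(O)(/C(C)=C/OC)C2=O)C1=O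
A8 | alternative 3 | 1,13-bis(2,5-dihydroxy-6-isopropoxy-3-methoxy-4-methylphenyl)tridecane | COc1c(C)c(O)c(OC(C)C)c(CCCCCCCCCCCCCc2c(OC(C)C)c(O)c(C)c(OC)c2O)c1O
A9 | alternative 3 | 1,13-bis(2-isopropoxy-5-methoxy-4-methyl-3,6-dioxocyclohexa-1,4-dien-1-yl)tridecane | COC1=C(C)C(=O)C(OC(C)C)=C(CCCCCCCCCCCCCC2=C(OC(C)C)C(=O)C(C)=C(OC)C2=O)C1=O
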